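The route disconnects the C7a=C12a double bond of the pyrido[1,2-a:3,4-b']diindole core, the edge shared by ring B (the N12 pyrrole) and ring C (the pyridine), into two carbonyl carbons: an aryl ketone (C7a) and an indole-2-carboxanilide carbon (C12a). A titanium-mediated reductive oxo-amide coupling joins them in one operation, closing ring B and giving an unsymmetrical 2,2'-biindole that already carries the C6–C7 two-carbon chain on C7a. Its precursor is the anilide of 6-bromoindole-2-carboxylic acid with a 2-aminophenyl 2-silyloxyethyl ketone. N5 alkylation, dehydrogenation and C13 formylation then finish the target.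

Key step: step 6

Remark: locants follow pyrido[1,2-a:3,4-b']diindole numbering (Br on C3, N5, CHO on C13), and the target has no stereocentre. The primary alcohol is carried as its tert-butyldiphenylsilyl (TBDPS) ether, which should survive both acidic Boc removal and the Lewis-acidic titanium/zinc chloride medium of the key step better than a smaller silyl ether.

Step 1
Reactants: 1 methyl 3-hydroxypropanoate
Product: 2 methyl 3-[(tert-butyldiphenylsilyl)oxy]propanoate
Conditions: TBDPSCl, imidazole, DMF, 0 °C → rt
Reagents that add atoms: tert-butyl(chloro)diphenylsilane, CC(C)(C)[Si](Cl)(c1ccccc1)c1ccccc1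
Why: Imidazole-promoted O-silylation of an unhindered primary alcohol is fast and should leave the methyl ester untouched.

Step 2
Reactants: 2 methyl 3-[(tert-butyldiphenylsilyl)oxy]propanoate
Product: 3 3-[(tert-butyldiphenylsilyl)oxy]-N-methoxy-N-methylpropanamide
Conditions: MeNH(OMe)·HCl, i-PrMgCl, THF, −20 → 0 °C; aq NH4Cl
Reagents that add atoms: N,O-dimethylhydroxylamine hydrochloride, CNOC.Cl
Why: Weinreb amide formation by direct aminolysis of the ester with the chloromagnesium amide of N,O-dimethylhydroxylamine, which at −20 °C should add to the ester carbonyl faster than it deprotonates the α-CH2, so the β-silyloxy group is not eliminated.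

Step 3
Reactants: 4 tert-butyl phenylcarbamate; 3 3-[(tert-butyldiphenylsilyl)oxy]-N-methoxy-N-methylpropanamide
Product: 6 tert-butyl (2-{3-[(tert-butyldiphenylsilyl)oxy]propanoyl}phenyl)carbamate, via dilithiated carbamate 5 (not isolated)
Conditions: t-BuLi (2.4 equiv), THF, −78 → −20 °C; then 3, −78 → 0 °C; aq NH4Cl
Reagents that add atoms: none
Why: Directed ortho-metalation, in which the N-lithiated Boc group steers t-BuLi to the ortho C–H and the aryllithium acylates the Weinreb amide through a chelated tetrahedral adduct that releases the ketone only on quench, so over-addition is excluded.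

Step 4
Reactants: 6 tert-butyl (2-{3-[(tert-butyldiphenylsilyl)oxy]propanoyl}phenyl)carbamate
Product: 7 1-(2-aminophenyl)-3-[(tert-butyldiphenylsilyl)oxy]propan-1-one
Conditions: TFA, CH2Cl2, 0 °C → rt; aq NaHCO3
Reagents that add atoms: none
Why: Acidolytic carbamate cleavage (loss of 2-methylpropene and CO2) should be far faster than cleavage of the bulky TBDPS ether, and the liberated aniline is tempered by its hydrogen bond to the ortho ketone.

Step 5
Reactants: 8 6-bromo-1H-indole-2-carboxylic acid; 7 1-(2-aminophenyl)-3-[(tert-butyldiphenylsilyl)oxy]propan-1-one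
Product: 10 6-bromo-N-(2-{3-[(tert-butyldiphenylsilyl)oxy]propanoyl}phenyl)-1H-indole-2-carboxamide, via 6-bromo-1H-indole-2-carbonyl chloride 9 (not isolated)
Conditions: (COCl)2, DMF (cat.), CH2Cl2/THF, 0 °C → rt; evaporate; then 7, pyridine, CH2Cl2, 0 °C → rt
Reagents that add atoms: none
Why: Acid chloride formation followed by N-acylation in pyridine (Schotten–Baumann-type amide synthesis) overcomes the low nucleophilicity of the hydrogen-bonded ortho-acyl aniline, while the indole N–H and C3 are deactivated by the 2-carbonyl group.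

Step 6
Reactants: 10 6-bromo-N-(2-{3-[(tert-butyldiphenylsilyl)oxy]propanoyl}phenyl)-1H-indole-2-carboxamide
Product: 11 6-bromo-3'-{2-[(tert-butyldiphenylsilyl)oxy]ethyl}-1H,1'H-2,2'-biindole
Conditions: TiCl3 (3 equiv), Zn dust (6 equiv), THF, reflux, argon; filtration through silica
Reagents that add atoms: none
Why: Zinc reduces TiCl3 to low-valent titanium, which binds the chelating oxo-amide and transfers an electron to the aryl ketone; the titanium-bound ketyl then attacks the amide carbonyl carbon in a 5-exo-trig closure of ring B, and the titanium diolate is deoxygenated, driven by strong Ti–O bonds and by aromatisation, to the C7a=C12a bond of the new indole. The closest known reaction type is the titanium-mediated reductive cyclisation of ortho-acylanilides to 2,3-disubstituted indoles (Fürstner indole synthesis, an intramolecular McMurry-type coupling). No stereocentre is created. The step needs intramolecular ketone–amide coupling to outrun intermolecular pinacol coupling, reduction of the aryl C–Br bond and loss of the β-silyloxy group. The rigid ortho-anilide, preorganised by its N–H···O=C hydrogen bond, holds the two carbonyls in a 1,5-relationship, and the amide alone is inert to the reagent, so reaction starts at the ketone. The reagent is generated in the presence of the substrate, so it should be consumed by the carbonyl pair before it attacks C–Br or the robust TBDPS ether.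

Step 7
Reactants: 11 6-bromo-3'-{2-[(tert-butyldiphenylsilyl)oxy]ethyl}-1H,1'H-2,2'-biindole
Product: 12 2-(6-bromo-1H,1'H-2,2'-biindol-3'-yl)ethan-1-ol
Conditions: TBAF, THF, 0 °C → rt
Reagents that add atoms: none
Why: Fluoride-driven Si–O cleavage (silyl ether deprotection) should free the primary alcohol without touching the aryl bromide or either indole.

Step 8
Reactants: 12 2-(6-bromo-1H,1'H-2,2'-biindol-3'-yl)ethan-1-ol
Product: 14 3-bromo-6,7-dihydro-12H-pyrido[1,2-a:3,4-b']diindole, via biindolylethyl methanesulfonate 13 (not isolated)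
Conditions: MsCl (1.05 equiv), i-Pr2NEt, THF, 0 °C; then Cs2CO3, DMF, 50 °C
Reagents that add atoms: none
Why: O-Sulfonylation of the primary alcohol, then deprotonation of the bromoindole N–H, gives an indolyl anion that displaces methanesulfonate in a 6-exo-tet SN2 cyclisation forming N5–C6, and the cesium counter-ion in DMF should favour N- over C13-alkylation.

Step 9
Reactants: 14 3-bromo-6,7-dihydro-12H-pyrido[1,2-a:3,4-b']diindole
Product: 15 3-bromo-12H-pyrido[1,2-a:3,4-b']diindole
Conditions: DDQ (1.1 equiv), dry 1,4-dioxane, rt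
Reagents that add atoms: none
Why: Quinone dehydrogenation, in which hydride abstraction from the C7 methylene (benzylic to the N12 indole) and loss of the C6 proton are driven by aromatisation of ring C to the pyrido[1,2-a]indole unit, under conditions that leave the C–Br bond intact.

Step 10
Reactants: 15 3-bromo-12H-pyrido[1,2-a:3,4-b']diindole
Product: 17 3-bromo-12H-pyrido[1,2-a:3,4-b']diindole-13-carbaldehyde, via dimethyliminium chloride 16 (not isolated)
Conditions: POCl3, DMF, 0 °C → rt; then aq NaOH, rt
Reagents that add atoms: N,N-dimethylformamide, CN(C)C=O; water, O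
Why: Vilsmeier–Haack formylation, in which C13 is the only unsubstituted pyrrole-type carbon and the most nucleophilic position of the pyrido[1,2-a]indole unit, and the iminium salt hydrolyses to the aldehyde on basic work-up.

Compound list
1 | methyl 3-hydroxypropanoate | COC(=O)CCO | starting material
2 | methyl 3-[(tert-butyldiphenylsilyl)oxy]propanoate | COC(=O)CCO[Si](c1ccccc1)(c1ccccc1)C(C)(C)C | intermediate
3 | 3-[(tert-butyldiphenylsilyl)oxy]-N-methoxy-N-methylpropanamide | CON(C)C(=O)CCO[Si](c1ccccc1)(c1ccccc1)C(C)(C)C | intermediate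
4 | tert-butyl phenylcarbamate | CC(C)(C)OC(=O)Nc1ccccc1 | starting material
5 | tert-butyl N-lithio-N-(2-lithiophenyl)carbamate | [Li]c1ccccc1N([Li])C(=O)OC(C)(C)C | intermediate
6 | tert-butyl (2-{3-[(tert-butyldiphenylsilyl)oxy]propanoyl}phenyl)carbamate | CC(C)(C)OC(=O)Nc1ccccc1C(=O)CCO[Si](c1ccccc1)(c1ccccc1)C(C)(C)C | intermediate
7 | 1-(2-aminophenyl)-3-[(tert-butyldiphenylsilyl)oxy]propan-1-one | Nc1ccccc1C(=O)CCO[Si](c1ccccc1)(c1ccccc1)C(C)(C)C | intermediate
8 | 6-bromo-1H-indole-2-carboxylic acid | O=C(O)c1cc2ccc(Br)cc2[nH]1 | starting material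
9 | 6-bromo-1H-indole-2-carbonyl chloride | O=C(Cl)c1cc2ccc(Br)cc2[nH]1 | intermediate
10 | 6-bromo-N-(2-{3-[(tert-butyldiphenylsilyl)oxy]propanoyl}phenyl)-1H-indole-2-carboxamide | O=C(Nc1ccccc1C(=O)CCO[Si](c1ccccc1)(c1ccccc1)C(C)(C)C)c1cc2ccc(Br)cc2[nH]1 | intermediate
11 | 6-bromo-3'-{2-[(tert-butyldiphenylsilyl)oxy]ethyl}-1H,1'H-2,2'-biindole | CC(C)(C)[Si](OCCc1c(-c2cc3ccc(Br)cc3[nH]2)[nH]c2ccccc12)(c1ccccc1)c1ccccc1 | intermediate
12 | 2-(6-bromo-1H,1'H-2,2'-biindol-3'-yl)ethan-1-ol | OCCc1c(-c2cc3ccc(Br)cc3[nH]2)[nH]c2ccccc12 | intermediate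
13 | 2-(6-bromo-1H,1'H-2,2'-biindol-3'-yl)ethyl methanesulfonate | CS(=O)(=O)OCCc1c(-c2cc3ccc(Br)cc3[nH]2)[nH]c2ccccc12 | intermediate
14 | 3-bromo-6,7-dihydro-12H-pyrido[1,2-a:3,4-b']diindole | Brc1ccc2cc3n(CCc4c-3[nH]c5ccccc45)c2c1 | intermediate
15 | 3-bromo-12H-pyrido[1,2-a:3,4-b']diindole | c1c2ccc(Br)cc2n2ccc3c4ccccc4[nH]c3c12 | intermediate
16 | N-[(3-bromo-12H-pyrido[1,2-a:3,4-b']diindol-13-yl)methylidene]-N-methylmethanaminium chloride | C[N+](C)=Cc1c2ccc(Br)cc2n2ccc3c4ccccc4[nH]c3c12.[Cl-] | intermediate
17 | 3-bromo-12H-pyrido[1,2-a:3,4-b']diindole-13-carbaldehyde | O=Cc1c2ccc(Br)cc2n2ccc3c4ccccc4[nH]c3c12 | target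

Total step count: 10
Longest linear sequence: 10 steps (1 → 2 → 3 → 6 → 7 → 10 → 11 → 12 → 14 → 15 → 17); compounds 4 and 8 enter as purchased.

Steps most likely to fail

Step 6. The low-valent titanium may reduce the aryl C–Br bond, or cleave or eliminate the β-silyloxy group, faster than it couples the two carbonyls, or ketyl dimerisation may outpace ring closure. The fallback builds the same biindole by a Fischer indole synthesis. It sets out from acid 8 and returns at alcohol 12.
- Acid chloride 9, made from 8 as in step 5, would be treated with N,O-dimethylhydroxylamine hydrochloride and Et3N in CH2Cl2 to give the Weinreb amide 6-bromo-N-methoxy-N-methyl-1H-indole-2-carboxamide F1.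
- Excess [3-(tert-butyldimethylsilyloxy)propyl]magnesium bromide, from commercial (3-bromopropoxy)(tert-butyl)dimethylsilane and Mg, in THF at 0 °C should give the ketone 1-(6-bromo-1H-indol-2-yl)-4-[(tert-butyldimethylsilyl)oxy]butan-1-one F2. One equivalent is spent on the indole N–H, and an alkyl Grignard reagent should not exchange with the aryl bromide at this temperature.
- Heating F2 with phenylhydrazine hydrochloride in aqueous ethanolic H2SO4 should form 1-(6-bromo-1H-indol-2-yl)-4-[(tert-butyldimethylsilyl)oxy]butan-1-one phenylhydrazone F3 in the flask. Its only possible ene-hydrazine undergoes the [3,3]-shift toward the CH2 group, and the acid removes the silyl ether in the same operation, giving 12, from which step 8 continues.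

Step 8. The ambident indolyl anion may alkylate at C13 instead of N5, which would lead to an indolo[2,3-a]carbazole skeleton, or the base may eliminate the sulfonate to a vinylindole. The fallback formylates before closing ring C, so that C13 is blocked and N5–H is acidified. It sets out from 11 and returns at the target 17.
- Vilsmeier–Haack formylation of 11 (POCl3, DMF, 0 °C; aq NaOH) at the only free pyrrole carbon should give 6-bromo-3'-{2-[(tert-butyldiphenylsilyl)oxy]ethyl}-1H,1'H-2,2'-biindole-3-carbaldehyde F4.
- TBAF in THF should give 6-bromo-3'-(2-hydroxyethyl)-1H,1'H-2,2'-biindole-3-carbaldehyde F5.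
- The 3-formyl group lowers the N–H pKa into the range that Mitsunobu alkylation accepts. PBu3 and 1,1'-(azodicarbonyl)dipiperidine in toluene should therefore close ring C by cyclodehydration to 3-bromo-6,7-dihydro-12H-pyrido[1,2-a:3,4-b']diindole-13-carbaldehyde F6.
- DDQ in dioxane, as in step 9, should then dehydrogenate C6–C7 and give 17.

Step 3. Ortho-lithiation may be incomplete, or the strongly basic dianion may deprotonate the α-CH2 of the Weinreb amide, with β-elimination of silanolate, instead of transferring the acyl group. The fallback reverses the order of bond formation and the oxidation level. It sets out from 3 and returns at 7, so steps 3 and 4 are bypassed.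
- DIBAL-H in THF at −78 °C should reduce 3 to 3-[(tert-butyldiphenylsilyl)oxy]propanal F7.
- 2-Nitrophenylmagnesium chloride, generated by iodine–magnesium exchange from 1-iodo-2-nitrobenzene and PhMgCl in THF at −40 °C, should add to F7 to give racemic 3-[(tert-butyldiphenylsilyl)oxy]-1-(2-nitrophenyl)propan-1-ol F8.
- Dess–Martin periodinane in CH2Cl2 should oxidise F8 to 3-[(tert-butyldiphenylsilyl)oxy]-1-(2-nitrophenyl)propan-1-one F9, which removes the stereocentre.
- Fe powder and NH4Cl in aqueous ethanol at 70 °C should reduce the nitro group to give 7, from which step 5 continues.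

Further compounds
F1 | step 6 | 6-bromo-N-methoxy-N-methyl-1H-indole-2-carboxamide | CON(C)C(=O)c1cc2ccc(Br)cc2[nH]1
F2 | step 6 | 1-(6-bromo-1H-indol-2-yl)-4-[(tert-butyldimethylsilyl)oxy]butan-1-one | CC(C)(C)[Si](C)(C)OCCCC(=O)c1cc2ccc(Br)cc2[nH]1
F3 | step 6 | 1-(6-bromo-1H-indol-2-yl)-4-[(tert-butyldimethylsilyl)oxy]butan-1-one phenylhydrazone | CC(C)(C)[Si](C)(C)OCCCC(=NNc1ccccc1)c1cc2ccc(Br)cc2[nH]1
F4 | step 8 | 6-bromo-3'-{2-[(tert-butyldiphenylsilyl)oxy]ethyl}-1H,1'H-2,2'-biindole-3-carbaldehyde | O=Cc1c(-c2[nH]c3ccccc3c2CCO[Si](c2ccccc2)(c2ccccc2)C(C)(C)C)[nH]c2cc(Br)ccc12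
F5 | step 8 | 6-bromo-3'-(2-hydroxyethyl)-1H,1'H-2,2'-biindole-3-carbaldehyde | O=Cc1c(-c2[nH]c3ccccc3c2CCO)[nH]c2cc(Br)ccc12
F6 | step 8 | 3-bromo-6,7-dihydro-12H-pyrido[1,2-a:3,4-b']diindole-13-carbaldehyde | O=Cc1c2ccc(Br)cc2n2CCc3c4ccccc4[nH]c3-c12
F7 | step 3 | 3-[(tert-butyldiphenylsilyl)oxy]propanal | O=CCCO[Si](c1ccccc1)(c1ccccc1)C(C)(C)C
F8 | step 3 | 3-[(tert-butyldiphenylsilyl)oxy]-1-(2-nitrophenyl)propan-1-ol (racemic) | OC(CCO[Si](c1ccccc1)(c1ccccc1)C(C)(C)C)c1ccccc1[N+](=O)[O-]
F9 | step 3 | 3-[(tert-butyldiphenylsilyl)oxy]-1-(2-nitrophenyl)propan-1-one | O=C(CCO[Si](c1ccccc1)(c1ccccc1)C(C)(C)C)c1ccccc1[N+](=O)[O-]
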